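The easy mistake is to read the excess of leftover substrate as a property of the recipe. It is better treated as a count, and the count is what you should follow through the flask.

common to all: left-handed substrate 0.25 M; right-handed substrate 0.25 M; precatalyst 21 mM
- Wednesday's: reagent 0.56 M (fed, over 40 min); run made earlier; the fed solution adds 0.10 times the starting volume
- Monday's: reagent 1.3 M (fed, over 40 min); run made earlier; the fed solution adds 0.10 times the starting volume
- Tuesday's: reagent 2 M (fed, over 40 min); run made earlier; the fed solution adds 0.10 times the starting volume
- delta: reagent 0.625 M (fed, over 40 min); the fed solution adds 0.10 times the starting volume; time 1.0 h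
- zeta: reagent 2.50 M (fed, over 40 min); the fed solution adds 0.10 times the starting volume; time 1.0 h

| run | time / min | right-handed substrate / % | left-handed substrate / % | left-handed product / % |
|---|---|---|---|---|
| Wednesday's | 3.00 | 49.7 | 50.1 | 0 |
| Wednesday's | 6.00 | 48.4 | 48.7 | 0 |
| Wednesday's | 12.0 | 47.0 | 47.3 | 0.8 |
| Wednesday's | 20.0 | 45.7 | 42.7 | 8.3 |
| Wednesday's | 40.0 | 33.8 | 31.8 | 23.1 |
| Monday's | 3.00 | 49.9 | 48.8 | 0 |
| Monday's | 6.00 | 49.4 | 47.9 | 3.3 |
| Monday's | 12.0 | 44.0 | 43.7 | 6.5 |
| Monday's | 20.0 | 37.4 | 36.4 | 17.2 |
| Monday's | 40.0 | 21.3 | 15.4 | 39.0 |
| Tuesday's | 8.00 | 48.5 | 46.4 | 5.0 |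
| Tuesday's | 15.0 | 40.9 | 37.6 | 15.5 |
| Tuesday's | 25.0 | 29.9 | 23.3 | 30.2 |
| Tuesday's | 30.0 | 22.2 | 15.8 | 35.4 |
| Tuesday's | 40.0 | 10.6 | 6.9 | 48.0 |

(each reading ± 1 percentage point)

- reagent is single-handed; left-handed substrate and right-handed substrate are mirror images of each other, charged as a racemate, each of them at the stated concentration
- charges are per starting volume, the dose included; the dosed solution carries all of it
- an excess is the difference of the two amounts in percent of their sum
- an excess is below zero if the other one leads
- the handed part of reagent does not stay in what it makes, so the products of the two hands are mirror images too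

1. which one finishes higher in excess of right-handed substrate over left-handed substrate among what is left of the two ("neither" within 2 percentage points) (delta / zeta / neither)
2. excess of right-handed substrate over left-handed substrate among what is left of the two at the end, delta
3. excess of right-handed substrate over left-handed substrate among what is left of the two at the end, zeta

Take a flask in slow motion. In the first minutes little shows: Wednesday's run reads 0% left-handed product at 6.00 min, with the substrates at 48.4% and 48.7%. By the middle, the hands part: Tuesday's run at 15.0 min has less left-handed substrate than right-handed, 37.6% against 40.9%.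

At the end of Tuesday's feed, count turnovers as L, the natural log of charged over left. The right hand has made 1.55 and the left hand 1.98. Their ratio is s, the hand ratio 1.28, a reading of the selectivity factor. If f is the right-handed fraction left and g is f raised to s minus 1, the excess is (1 − g)/(1 + g). But Tuesday's left-handed product reads 48.0%, higher than the 43.1% that the left-handed substrate has given up. That hints that substrate changes hand, so this s is a net figure.

Now the end. Take L to grow with [reagent] times time. The rising feed counts as half its length at full [reagent], and the hold adds the same, so the final count is twice that at the end of the feed. Scaling the right-handed count of Wednesday's run by charge for delta and that of Tuesday's run for zeta, and neglecting reagent used, I get 0.874 for delta and 3.88 for zeta. My own excesses are then 12.0% for delta and 49.0% for zeta.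

The forecast, whose figures differ from mine, says zeta finishes higher, with 11% for delta (6% to 16%) and 50% for zeta (35% to 65%), adding “This one is very uncertain”.

The simulation gives zeta higher, with 6.59% for delta and 42.7% for zeta, so the forecast's zeta stands 7.3 percentage points too high.

    reagent + right-handed substrate → right-handed product (k = 6.39 × 10⁻⁴ L mol⁻¹ s⁻¹)
    reagent + racemization catalyst → spent catalyst (k = 0.00112 L mol⁻¹ s⁻¹)
    left-handed substrate + racemization catalyst ⇌ right-handed substrate + racemization catalyst, rate k3*[racemization catalyst]*[left-handed substrate] forward; the back reaction follows from the equilibrium constant (k = 0.376 L mol⁻¹ s⁻¹)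
    racemization catalyst ⇌ dormant form (K = 6.33, k = 9.39 × 10⁻⁴ s⁻¹)
    precatalyst ⇌ racemization catalyst (K = 0.170, k = 0.00108 s⁻¹)
    reagent + left-handed substrate → left-handed product (k = 0.00116 L mol⁻¹ s⁻¹)

Zeta leads through its larger reagent charge: with delta's charge, zeta gives 6.59% instead of 42.7%. Zeta keeps 3.2% of its right-handed substrate at 1.00 h, a count of 3.44, and s turns that into 44.3%, close to the computed value. A neighbour of zeta charged with 8.40 mM of precatalyst keeps 4.1%, for which s gives 41.5%. The computed result is 61.6%, so the s read at 21 mM does not carry over to that flask.

Readings and results were computed with made-up constants, and the scatter is random.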